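**Plan**
- **Difficulty:** two E-trisubstituted alkenes sit in a skipped polyene, and the C-prenyl bond is ortho to a free phenol, where O-alkylation, SN2′ attack and chroman closure compete. There is no stereocentre.
- **Enabling feature:** the phenol O (on arene C4) and side-chain C3′ are linked through C4–C3(arene)–C1′–C2′. An extra O–C3′ bond therefore closes a six-membered 4H-chromene (O1–C2=C3–C4–C4a–C8a) that is not in the target. In that ring O and C1′ can only be cis on C2′=C3′.
- **Cuts:** first C3′–CH3 (with O–C3′ reconnection), then C3′–C4′. Both are made at the former lactone carbonyl carbon of a 3,4-dihydrocoumarin, which serves as a 1,1-dielectrophile. Then C5′–C6′ and C7′–CH3, back to the alkyne from dihydro-β-ionone, which brings the trimethylcyclohexene ring.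
- **Forward:** the C13 ketone goes to the alkyne and then to the (E)-C16 triene. Separately, the formyl-hydroxybenzoate goes to the coumarin, the dihydrocoumarin and the ketene acetal phosphate. A B-alkyl Suzuki coupling joins both halves at chromene C2, the ester becomes the carboxylate, and Ni/MeMgBr exchanges the ring C2–O bond for C–CH3 and opens the temporary ring to the target.
- **Geometry:** Δ6′ comes from syn-carboalumination and a retentive coupling. Δ2′ comes from the ring constraint and a retentive C–O to C–CH3 exchange.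

Key step: step 8

Assumption: the target has no stereocentre, so "single enantiomer" is read as the single (2′E,6′E) geometric isomer drawn in the SMILES.

**Step 1**
Reactants: 1 dihydro-β-ionone [4-(2,6,6-trimethylcyclohex-1-en-1-yl)butan-2-one]
Product: 5 2-(but-3-yn-1-yl)-1,3,3-trimethylcyclohex-1-ene, via kinetic lithium enolate 2 (not isolated), via enol diethyl phosphate 3 (not isolated), via lithium acetylide 4 (not isolated)
Conditions: LDA (1.05 equiv), THF, −78 °C; ClP(O)(OEt)2, −78 °C → rt; then LDA (2.3 equiv), THF, −78 °C → rt; H2O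
Reagents that add atoms: LDA, [Li+].CC(C)[N-]C(C)C (Li in 2 and 4 only); diethyl chlorophosphate, CCOP(=O)(Cl)OCC (phosphoryl group in 3 only; none of these atoms remains in 5)
Why: Kinetic deprotonation at CH3, O-phosphorylation and base-induced 1,2-elimination of the enol phosphate (the known methyl ketone → terminal alkyne sequence for terpenoid methyl ketones) should give the alkyne, the tetrasubstituted ring alkene being inert to amide bases.

**Step 2**
Reactants: 5 2-(but-3-yn-1-yl)-1,3,3-trimethylcyclohex-1-ene
Product: 7 1,3,3-trimethyl-2-[(3E)-3-methylhexa-3,5-dien-1-yl]cyclohex-1-ene, via dimethyl[(1E)-2-methyl-4-(2,6,6-trimethylcyclohex-1-en-1-yl)but-1-en-1-yl]alane 6 (not isolated)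
Conditions: Me3Al (2 equiv), Cp2ZrCl2 (0.25 equiv), (CH2Cl)2, rt; volatiles removed in vacuo; vinyl bromide (THF solution), Pd(PPh3)4 (5 mol %), ZnCl2 (20 mol %), THF, rt
Reagents that add atoms: trimethylaluminium, C[Al](C)C (CH3 on C7′; AlMe2 in 6 only); vinyl bromide, C=CBr (C5′ and C4′)
Why: Zr-catalysed Negishi carboalumination adds CH3 and Al syn across the terminal alkyne with Al on the terminal carbon, and the Pd/Zn co-catalysed Negishi-type alkenyl–alkenyl coupling proceeds with retention, which fixes the E geometry of the future C6′=C7′ bond.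

**Step 3**
Reactants: 8 methyl 3-formyl-4-hydroxybenzoate
Product: 10 methyl 2-oxo-2H-chromene-6-carboxylate, via methyl 3-[(1E)-3-ethoxy-3-oxoprop-1-en-1-yl]-4-hydroxybenzoate 9 (not isolated)
Conditions: Ph3P=CHCO2Et, PhNEt2, reflux
Reagents that add atoms: ethyl (triphenylphosphoranylidene)acetate, CCOC(=O)C=P(c1ccccc1)(c1ccccc1)c1ccccc1
Why: Wittig olefination of the salicylaldehyde, followed at the reflux temperature by E→Z isomerisation and lactonisation of the o-hydroxycinnamate, is a standard coumarin synthesis that leaves the methyl benzoate untouched.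

**Step 4**
Reactants: 10 methyl 2-oxo-2H-chromene-6-carboxylate
Product: 11 methyl 2-oxo-3,4-dihydro-2H-chromene-6-carboxylate (the 6-methoxycarbonyl dihydrocoumarin)
Conditions: H2 (4 bar), 10 % Pd/C, EtOAc, 50 °C
Reagents that add atoms: none
Why: Heterogeneous catalytic hydrogenation saturates only the conjugated C3=C4 bond of the coumarin, and the non-nucleophilic solvent keeps the aryl lactone closed.

**Step 5**
Reactants: 11 methyl 2-oxo-3,4-dihydro-2H-chromene-6-carboxylate
Product: 13 methyl 2-[(diphenoxyphosphoryl)oxy]-4H-chromene-6-carboxylate, via potassium lactone enolate 12 (not isolated)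
Conditions: (PhO)2P(O)Cl premixed with 11, THF–DMPU, −78 °C; KHMDS added dropwise; Et3N-buffered work-up
Reagents that add atoms: diphenyl chlorophosphate, O=P(Cl)(Oc1ccccc1)Oc1ccccc1; KHMDS, C[Si](C)(C)[N-][Si](C)(C)C.[K+] (K in 12 only)
Why: Enolisation at the only acidic C–H (lactone C3) with internal quench is the standard formation of lactone-derived ketene acetal phosphates, benzo-fused aryl lactones included, and trapping the enolate as it forms forestalls ring-opening to ketene/phenoxide and Claisen self-condensation.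

**Step 6**
Reactants: 7 1,3,3-trimethyl-2-[(3E)-3-methylhexa-3,5-dien-1-yl]cyclohex-1-ene; 13 methyl 2-[(diphenoxyphosphoryl)oxy]-4H-chromene-6-carboxylate
Product: 15 methyl 2-[(3E)-4-methyl-6-(2,6,6-trimethylcyclohex-1-en-1-yl)hex-3-en-1-yl]-4H-chromene-6-carboxylate, via 9-[(3E)-4-methyl-6-(2,6,6-trimethylcyclohex-1-en-1-yl)hex-3-en-1-yl]-9-borabicyclo[3.3.1]nonane 14 (not isolated)
Conditions: 7, 9-BBN-H (slightly less than 1 equiv per 7), THF, 0 °C → rt; then 13, PdCl2(dppf) (5 mol %), 3 M aq Cs2CO3, DMF, rt → 50 °C
Reagents that add atoms: 9-BBN-H, B1C2CCCC1CCC2 (boron cage in 14 only; nothing but H remains in 15)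
Why: 9-BBN adds only to the monosubstituted terminus of the 1,3-diene (as in the known selective hydroboration of 4-methyl-1,3-dienes to homoallylic boranes), and B-alkyl Suzuki–Miyaura coupling with a lactone-derived ketene acetal phosphate is an established, regiospecific entry to 2-alkyl cyclic enol ethers with the double bond fixed at C2=C3.

**Step 7**
Reactants: 15 methyl 2-[(3E)-4-methyl-6-(2,6,6-trimethylcyclohex-1-en-1-yl)hex-3-en-1-yl]-4H-chromene-6-carboxylate
Product: 16 potassium 2-[(3E)-4-methyl-6-(2,6,6-trimethylcyclohex-1-en-1-yl)hex-3-en-1-yl]-4H-chromene-6-carboxylate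
Conditions: KOSiMe3 (1.1 equiv), THF, rt → 40 °C; concentrate, triturate (pentane), dry in vacuo
Reagents that add atoms: potassium trimethylsilanolate, C[Si](C)(C)[O-].[K+]
Why: Silanolate-mediated cleavage of a methyl benzoate runs under anhydrous, non-acidic conditions, so the acid-labile enol ether survives and the carboxyl group is obtained as the dry carboxylate that resists the Grignard reagent of step 8.

**Step 8**
Reactants: 16 potassium 2-[(3E)-4-methyl-6-(2,6,6-trimethylcyclohex-1-en-1-yl)hex-3-en-1-yl]-4H-chromene-6-carboxylate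
Product: 18 cacospongin D, 4-hydroxy-3-[(2E,6E)-3,7-dimethyl-9-(2,6,6-trimethylcyclohex-1-en-1-yl)nona-2,6-dien-1-yl]benzoic acid, via its bromomagnesium phenoxide/potassium carboxylate 17 (not isolated)
Conditions: MeMgBr (4 equiv), NiCl2(PPh3)2 (10 mol %), PhMe–THF, 70 °C; then cold 0.5 M HCl to pH 3, EtOAc, 0 °C
Reagents that add atoms: methylmagnesium bromide, C[Mg]Br (CH3 on C3′; MgBr in 17 only)
Why: Ni(0), formed from the precatalyst and MeMgBr, inserts into the alkenyl C2–O1 bond of the 4H-chromene, the nickel-bound phenoxide is exchanged for methyl by the Grignard reagent, and reductive elimination forms C3′–CH3 with retention at the alkenyl carbon, which opens the ring. The closest known reaction type is the nickel-catalysed Kumada-type coupling of Grignard reagents with cyclic enol ethers (5-alkyl-2,3-dihydrofurans, 6-alkyl-3,4-dihydro-2H-pyrans, benzofurans), which gives trisubstituted homoallylic alcohols or o-alkenylphenols with retention. No ring is closed and no stereocentre is formed; the only stereo-element, the C2′=C3′ geometry, is controlled by the six-membered ring, which holds O1 and C4 (the future C1′) cis, so methyl takes the place of oxygen cis to C1′ and the long chain ends up trans, i.e. E. Site selectivity between the two C–O bonds of O1 is needed and is secured because a C(aryl)–O bond of a monocyclic benzene is the least reactive ether class under Ni/PPh3, whereas the alkenyl C–O bond carries a phenoxide leaving group. Chemoselectivity at the carboxyl group is secured by carrying it as the carboxylate, and methyl has no β-hydrogen, so no nickel hydride arises that could reduce the C–O bond or move the skipped alkenes into conjugation. The same event frees the phenol, so brief cold dilute acid should deliver 18 without a deprotection step under which an o-prenylphenol could close to a chroman.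

**Compound list**
1 | dihydro-β-ionone | CC(=O)CCC1=C(C)CCCC1(C)C | starting material
2 | lithium 4-(2,6,6-trimethylcyclohex-1-en-1-yl)but-1-en-2-olate | [Li+].[O-]C(=C)CCC1=C(C)CCCC1(C)C | intermediate
3 | diethyl 4-(2,6,6-trimethylcyclohex-1-en-1-yl)but-1-en-2-yl phosphate | CCOP(=O)(OCC)OC(=C)CCC1=C(C)CCCC1(C)C | intermediate
4 | lithium 4-(2,6,6-trimethylcyclohex-1-en-1-yl)but-1-yn-1-ide | [Li+].[C-]#CCCC1=C(C)CCCC1(C)C | intermediate
5 | 2-(but-3-yn-1-yl)-1,3,3-trimethylcyclohex-1-ene | C#CCCC1=C(C)CCCC1(C)C | intermediate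
6 | dimethyl[(1E)-2-methyl-4-(2,6,6-trimethylcyclohex-1-en-1-yl)but-1-en-1-yl]alane | C[Al](C)/C=C(\C)CCC1=C(C)CCCC1(C)C | intermediate
7 | 1,3,3-trimethyl-2-[(3E)-3-methylhexa-3,5-dien-1-yl]cyclohex-1-ene | C=C/C=C(\C)CCC1=C(C)CCCC1(C)C | intermediate
8 | methyl 3-formyl-4-hydroxybenzoate | COC(=O)c1ccc(O)c(C=O)c1 | starting material
9 | methyl 3-[(1E)-3-ethoxy-3-oxoprop-1-en-1-yl]-4-hydroxybenzoate | CCOC(=O)/C=C/c1cc(ccc1O)C(=O)OC | intermediate
10 | methyl 2-oxo-2H-chromene-6-carboxylate | COC(=O)c1ccc2OC(=O)C=Cc2c1 | intermediate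
11 | methyl 2-oxo-3,4-dihydro-2H-chromene-6-carboxylate | COC(=O)c1ccc2OC(=O)CCc2c1 | intermediate
12 | potassium 6-(methoxycarbonyl)-4H-chromen-2-olate | [K+].[O-]C1=CCc2cc(ccc2O1)C(=O)OC | intermediate
13 | methyl 2-[(diphenoxyphosphoryl)oxy]-4H-chromene-6-carboxylate | COC(=O)c1ccc2OC(=CCc2c1)OP(=O)(Oc1ccccc1)Oc1ccccc1 | intermediate
14 | 9-[(3E)-4-methyl-6-(2,6,6-trimethylcyclohex-1-en-1-yl)hex-3-en-1-yl]-9-borabicyclo[3.3.1]nonane | CC1=C(CC/C(C)=C/CCB2C3CCCC2CCC3)C(C)(C)CCC1 | intermediate
15 | methyl 2-[(3E)-4-methyl-6-(2,6,6-trimethylcyclohex-1-en-1-yl)hex-3-en-1-yl]-4H-chromene-6-carboxylate | COC(=O)c1ccc2OC(CC/C=C(\C)CCC3=C(C)CCCC3(C)C)=CCc2c1 | intermediate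
16 | potassium 2-[(3E)-4-methyl-6-(2,6,6-trimethylcyclohex-1-en-1-yl)hex-3-en-1-yl]-4H-chromene-6-carboxylate | [K+].[O-]C(=O)c1ccc2OC(CC/C=C(\C)CCC3=C(C)CCCC3(C)C)=CCc2c1 | intermediate
17 | bromomagnesium phenoxide/potassium carboxylate of cacospongin D | CC1=C(CC/C(C)=C/CC/C(C)=C/Cc2cc(ccc2[O-])C([O-])=O)C(C)(C)CCC1.[Mg+2].[Br-].[K+] | intermediate
18 | cacospongin D | CC1=C(CC/C(C)=C/CC/C(C)=C/Cc2cc(C(=O)O)ccc2O)C(C)(C)CCC1 | target

**Step count**
Total step count: 8.
Longest linear sequence: 6 (steps 3–8, from 8).

**Steps most likely to fail**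

**Step 8.**
- **Risk:** oxidative addition may be sluggish if the carboxylate salt precipitates from the low-polarity medium. The alkenyl–nickel intermediate may partly lose its geometry. The Grignard reagent may slowly attack the carboxylate at the temperature required.
- **Fallback:** it sets out from borane 14 and comes back at 18. It makes the C1′–C2′ bond by alkenyl–benzyl coupling and takes the Δ2′ geometry from a second carboalumination.
  - Oxidation of 14 (NaOH/H2O2) gives the homoallylic alcohol F1.
  - I2/PPh3/imidazole converts it into the homoallylic iodide F2.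
  - Lithium acetylide–ethylenediamine in DMSO gives the terminal enyne F3.
  - Me3Al/cat. Cp2ZrCl2 gives the (E)-dienylalane F4.
  - Ni(0)- or Pd(0)-catalysed coupling of F4 with commercial methyl 3-(bromomethyl)-4-methoxybenzoate gives the O-methyl ether methyl ester F5.
  - NaSEt in hot DMF removes both methyl groups by SN2 attack and, after mild acidification, gives 18.

**Step 6.**
- **Risk:** over-hydroboration or allylic (1,4-type) hydroboration of the conjugated diene is possible. The aqueous base may also hydrolyse the aryl ketene acetal phosphate faster than transmetalation occurs.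
- **Fallback:** it sets out from alkenylalane 6 (made from 5 as in step 2) and comes back at 15. It avoids both the diene hydroboration and water.
  - n-BuLi converts 6 into the lithium aluminate F6.
  - F6 opens ethylene oxide to give the homoallylic alcohol F1, and iodination as above gives the iodide F2.
  - Zinc insertion (Zn, LiCl, THF) gives the alkylzinc iodide F7.
  - Anhydrous Negishi coupling of F7 with 13 (Pd(PPh3)4, THF) gives 15.

**Step 5.**
- **Risk:** the aryl-lactone enolate may open to ketene/phenoxide, Claisen self-condensation may intervene, or the phosphate may be lost by hydrolysis during purification.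
- **Fallback:** it sets out from 11 and comes back at 15. It reverses the polarity of C2 from electrophile to carbanion.
  - DIBAL-H (1 equiv, −78 °C) reduces the more electrophilic aryl lactone to the racemic lactol F8.
  - PhSO2H/CaCl2 gives the racemic 2-(phenylsulfonyl)chromane F9.
  - Deprotonation (LDA, THF–DMPU, −78 °C) and alkylation with the iodide F2 (made as described above) gives the racemic alkylated sulfone F10.
  - On warming, F10 loses sulfinate (the known alkylation–elimination of 2-sulfonyl cyclic ethers) to give the endocyclic enol ether 15.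

**Further compounds**
F1 | step 8 | (3E)-4-methyl-6-(2,6,6-trimethylcyclohex-1-en-1-yl)hex-3-en-1-ol | CC1=C(CC/C(C)=C/CCO)C(C)(C)CCC1
F2 | step 8 | 2-[(3E)-6-iodo-3-methylhex-3-en-1-yl]-1,3,3-trimethylcyclohex-1-ene | CC1=C(CC/C(C)=C/CCI)C(C)(C)CCC1
F3 | step 8 | 1,3,3-trimethyl-2-[(3E)-3-methyloct-3-en-7-yn-1-yl]cyclohex-1-ene | CC1=C(CC/C(C)=C/CCC#C)C(C)(C)CCC1
F4 | step 8 | [(1E,5E)-2,6-dimethyl-8-(2,6,6-trimethylcyclohex-1-en-1-yl)octa-1,5-dien-1-yl]dimethylalane | CC1=C(CC/C(C)=C/CC/C(C)=C/[Al](C)C)C(C)(C)CCC1
F5 | step 8 | methyl 3-[(2E,6E)-3,7-dimethyl-9-(2,6,6-trimethylcyclohex-1-en-1-yl)nona-2,6-dien-1-yl]-4-methoxybenzoate | CC1=C(CC/C(C)=C/CC/C(C)=C/Cc2cc(C(=O)OC)ccc2OC)C(C)(C)CCC1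
F6 | step 6 | lithium butyl(dimethyl)[(1E)-2-methyl-4-(2,6,6-trimethylcyclohex-1-en-1-yl)but-1-en-1-yl]aluminate | [Li+].CCCC[Al-](C)(C)/C=C(\C)CCC1=C(C)CCCC1(C)C
F7 | step 6 | [(3E)-4-methyl-6-(2,6,6-trimethylcyclohex-1-en-1-yl)hex-3-en-1-yl]zinc iodide | CC1=C(CC/C(C)=C/CC[Zn]I)C(C)(C)CCC1
F8 | step 5 | methyl 2-hydroxy-3,4-dihydro-2H-chromene-6-carboxylate (racemic) | COC(=O)c1ccc2OC(O)CCc2c1
F9 | step 5 | methyl 2-(phenylsulfonyl)-3,4-dihydro-2H-chromene-6-carboxylate (racemic) | COC(=O)c1ccc2OC(CCc2c1)S(=O)(=O)c1ccccc1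
F10 | step 5 | methyl 2-[(3E)-4-methyl-6-(2,6,6-trimethylcyclohex-1-en-1-yl)hex-3-en-1-yl]-2-(phenylsulfonyl)-3,4-dihydro-2H-chromene-6-carboxylate (racemic) | COC(=O)c1ccc2OC(CC/C=C(\C)CCC3=C(C)CCCC3(C)C)(CCc2c1)S(=O)(=O)c1ccccc1
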